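# Proposed synthesis of the (R)-hydroxyphthalide depsidone CNP0367167.1 (compound 22)

## Analysis of the target

The target 22 is a depsidone. Benzene rings A and B are joined by a diaryl ether oxygen and by an aryl ester, which together close a seven-membered dioxepinone; ring B is also fused to a five-membered 3-hydroxy-lactone (a hydroxyphthalide). Ring A carries, in order, OMe, H, CH3, the ester carbonyl, the ether oxygen and CH2OH. Ring B has no hydrogen and carries, in order, the ether oxygen, the ester oxygen, CH3, a free phenol, the lactone carbonyl and the lactol carbon. The lactol carbon is the only stereocentre and is (R); it is a hemiacylal and can lose its configuration by opening to the formyl acid. The sensitive groups are the aryl ester of the seven-membered ring (hydroxide, alkoxide), the benzylic alcohol between two oxygen-bearing carbons (ionises in acid), the lactol (base, hydride) and the hydroquinone-type oxygenation of ring B (oxidants). Three things make the synthesis hard: a hexasubstituted ring B with three oxygens that must be told apart, a diaryl ether with four ortho substituents, and a stereocentre that can only be set at the very end. The plan rests on ring B. Its ether-bearing and phenol-bearing carbons are para; between them lie the vicinal lactone-carbonyl and lactol carbons on one side and the ester-oxygen and methyl carbons on the other. This is the pattern formed when a 2,4-dioxygenated 3-methylfuran adds through C2 and C5 to an alkyne carrying an ester and a masked formyl group, and the oxygen bridge then opens.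

## Retrosynthetic reasoning

**22 from 21 and 20.** The stereocentre is disconnected last. Racemic lactol 20 racemises through its open form, so an acylative dynamic kinetic resolution can convert all of it into the configurationally stable (R)-acylal 21. Enzymatic deacylation of 21 breaks only acyl–oxygen bonds, so the C–O bonds at the stereocentre are not touched. The primary alcohol is acetylated and released in the same two operations and needs no separate protecting group.

**20 from 18 (through 19).** The lactol ring is cut at the lactone C–O bond and taken back to a tert-butyl ester and a diethyl acetal on neighbouring ring B carbons. Both fall to acid. This matters because the aryl ester of the seven-membered ring would not survive saponification of an ordinary alkyl ester. The two silyl ethers (phenol, benzylic alcohol) are removed in the same flask.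

**18 from 17, and 17 from 16.** The seven-membered ring is opened at the ester C(=O)–O bond. The forward closure is intramolecular and can only involve the ring B hydroxyl ortho to the ether oxygen, so there is no regiochemical question. Acid 17 comes from 16 by hydrogenolysis, which frees the ring A carboxyl (benzyl ester) and that ring B hydroxyl (benzyl ether) together.

**16 from 15 and 14.** The hydroxymethyl carbon is taken back to an aldehyde. The aldehyde is needed one step earlier as an activating group; once it has done that job it is reduced and silylated.

**14 from 8 and 13.** The diaryl ether is cut at the ring A carbon–oxygen bond. In fluoride 13 that carbon lies between a formyl and an ester group, so substitution by a phenoxide is an addition–elimination that tolerates four ortho substituents. The oxygen stays on ring B, where phenol 8 carries it as its only free hydroxyl. The neighbouring oxygen of 8 is a benzyl ether and not a silyl ether, because a silyl group would migrate between two vicinal phenolic oxygens under base and blur the distinction between ether oxygen and ester oxygen.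

**13 from 9 (through 10, 11, 12).** Ring A needs no ring construction. Orsellinic acid 9 already has the methyl group, the carboxyl and both oxygens. Benzylation of the acid, methylation of the free para hydroxyl, ortho-formylation and deoxyfluorination of the chelated hydroxyl give 13.

**8 from 3 and 6 (through 7).** Both C–C bonds between the furan carbons and the alkyne carbons are cut. Furan 3 supplies four ring carbons with the methyl group and two oxygens; alkyne 6 supplies the two carbons bearing the ester and the acetal; the bridge oxygen of adduct 7 becomes the free phenol. All six substituents of ring B, with the three oxygens as phenol, benzyl ether and silyl ether, come from one step.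

**3 from 1 (through 2), and 6 from 4 (through 5).** Furan 3 is the silyl dienol ether of benzyl tetronate 2, made by O-benzylation of alpha-methyltetronic acid 1. Alkyne 6 is the C-acylation product of lithium acetylide 5, made from propargyl aldehyde acetal 4. The ester is tert-butyl for the reason given under 20.

## Alternatives that were turned down

**Alternative 1:** The diaryl ether bond on ring A and the C–C bond to the future hydroxymethyl carbon are cut together. Forward, a ring B phenoxide would add to the aryne 3-methoxy-5-methylbenzyne A2 at the carbon meta to methoxy, and the aryl anion left ortho to methoxy would be carboxylated to give the diaryl ether acid A1.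
- For it: a hindered diaryl ether forms without a metal and without an activated halide, and the inductive effect of methoxy controls where the nucleophile adds. On the ether bond itself this plan is stronger than the chosen one, which needs a four-step ring A fluoride.
- Against it: in A1 the ring A carbon between methyl and ether oxygen still bears hydrogen. The carbonyl of the seven-membered ring must therefore be introduced afterwards, while the carboxyl just made must be reduced to the hydroxymethyl group, so both ring A carbons arrive at the wrong oxidation level.
- The aryl anion can also be protonated by any phenol present, and the phenoxide can itself be carboxylated.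
- The plan also presupposes a fully substituted ring B phenol and has no way to build it.
- Comparison: the chosen route gives up the easier etherification but makes ring B in one step and takes a ring A with every carbon in place from a commercial arene.

**Alternative 2:** The ring A C–C bond between the ester-bearing and methyl-bearing carbons is cut. Forward, the aryl 3,5,7-trioxooctanoate A4 would cyclise by aldol addition and dehydrate to the depside A3, an orsellinate ester of a bromo ring B phenol.
- For it: the ester link exists before the ether, so the later ether closure onto the bromide is intramolecular. On that point it equals or beats an intermolecular substitution.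
- Against it: in A4 the leaving group is a hindered, electron-poor phenoxide. Base can expel it by O-cyclisation to a pyranone or by acyl transfer in preference to the aldol.
- After A3 there remain a selective O-methylation, a C-hydroxymethylation between two oxygens and a ring closure at a bromide flanked on both sides.
- The ring it builds is the one that can be bought, and the hexasubstituted bromo ring B must come from elsewhere.
- Comparison: the chosen route invests its ring-forming step in ring B, where no commercial arene exists.

**Alternative 3:** Two C–C bonds of ring A are cut. Forward, the fused pyranone A6 would add 1,1-dimethoxyethene A7, lose CO2 and methanol, and give the protected depsidone A5.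
- For it: the polarity of A6 and A7 is matched, the seven-membered ring is closed before ring A exists so no hindered etherification between two arenes is needed, and A5 is a late intermediate close to 18. On convergence at the end it is at least as strong as the chosen plan.
- Against it: A6 is a harder target than A5. It needs a pyranone carrying an aryloxy group, an acyl group and a silyloxymethyl group, tied to ring B through an ester and an enol ether, and both links are electrophilic towards the ketene acetal and the methanol set free.
- It again builds ring A from scratch and leaves ring B unsolved.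
- Comparison: the chosen route reaches the stage of 18 from two short branches and builds only the ring that has to be built.

Key step: step 4

## Remarks on the chemistry (assumptions)

- The lactol carbon can epimerise by ring–chain tautomerism. It is assumed that free (R)-lactol 22 keeps its configuration in neutral, aprotic medium at or below room temperature, so the stereocentre is set in the last two steps and 22 is isolated without contact with acid, base or protic solvent.
- The sense of induction of the acyl-transfer catalyst in step 15 is not predicted here. The antipode that gives the (R)-acylal is to be identified on a model 3-hydroxyphthalide and confirmed on 21.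

## Route

Step 1
Reactants: 1 4-hydroxy-3-methylfuran-2(5H)-one (alpha-methyltetronic acid)
Product: 2 4-(benzyloxy)-3-methylfuran-2(5H)-one
Conditions: BnOH, TsOH·H2O (cat.), toluene, reflux, Dean–Stark
Reagents that add atoms: benzyl alcohol, OCc1ccccc1
Why: Acid-catalysed enol etherification (vinylogous Fischer esterification) of the tetronic acid; the 3-methyl group blocks C-alkylation and removal of water drives the equilibrium.

Step 2
Reactants: 2 4-(benzyloxy)-3-methylfuran-2(5H)-one
Product: 3 4-(benzyloxy)-2-[(tert-butyldimethylsilyl)oxy]-3-methylfuran
Conditions: TBSOTf, Et3N, CH2Cl2, 0 °C; pentane extraction, used crude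
Reagents that add atoms: tert-butyldimethylsilyl trifluoromethanesulfonate, CC(C)(C)[Si](C)(C)OS(=O)(=O)C(F)(F)F
Why: Standard silyloxyfuran formation: O-silylation of the lactone carbonyl and gamma-deprotonation by the amine aromatise the butenolide; the product is moisture-sensitive and is used directly.

Step 3
Reactants: 4 3,3-diethoxyprop-1-yne
Product: 6 tert-butyl 4,4-diethoxybut-2-ynoate, via lithium acetylide 5 (not isolated)
Conditions: n-BuLi, THF, −78 °C; then added to Boc2O, THF, −78 → 0 °C
Reagents that add atoms: di-tert-butyl dicarbonate, CC(C)(C)OC(=O)OC(=O)OC(C)(C)C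
Why: Deprotonation of the terminal alkyne and C-acylation of the acetylide by the dicarbonate, with inverse addition to suppress a second addition; the tert-butyl ester is chosen because it later falls to acid and not to hydroxide.

Step 4
Reactants: 3 4-(benzyloxy)-2-[(tert-butyldimethylsilyl)oxy]-3-methylfuran; 6 tert-butyl 4,4-diethoxybut-2-ynoate
Product: 8 tert-butyl 4-(benzyloxy)-6-[(tert-butyldimethylsilyl)oxy]-2-(diethoxymethyl)-3-hydroxy-5-methylbenzoate, via oxanorbornadiene 7 (not isolated)
Conditions: 3 (1.1 equiv), toluene (1 M), 90 °C, sealed tube, N2; no Lewis acid; Et3N-deactivated SiO2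
Reagents that add atoms: none
Why: The electron-rich furan 3 adds thermally to the electron-poor alkyne 6 in a strongly asynchronous [4+2] cycloaddition (at the limit a Michael addition followed by closure of the zwitterion) to give the 7-oxanorbornadiene 7. In 7 the bridge C–O bond at the silyloxy-bearing bridgehead ionises to a cyclohexadienyl cation stabilised by the silyloxy and benzyloxy groups, the other bridgehead loses its proton, and the bridge oxygen remains as the free phenol of 8. The closest known reaction type is the Diels–Alder reaction of 2-silyloxyfurans with acetylenic esters, which opens to para-silyloxy phenols. Ring B is closed by an intermolecular [4+2] cycloaddition that forms both new C–C bonds and is aromatised by bridge opening, with no fragment lost. No stereocentre remains, since the two bridgehead centres of racemic 7 are erased on aromatisation. The step needs regioselectivity: furan C5, unsubstituted and the most nucleophilic terminus, bonds to the alkyne carbon beta to the ester, which bears the acetal, so the acetal ends next to the new phenol and the ester next to the silyloxy carbon; polar and steric preferences point the same way. No Lewis acid is used, because it would ionise the acetal and divert 3 into a vinylogous Mukaiyama addition. The silyl group stays on the oxygen where it was introduced, so the three oxygens of 8 leave the step as phenol, benzyl ether and silyl ether.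

Step 5
Reactants: 9 2,4-dihydroxy-6-methylbenzoic acid (orsellinic acid)
Product: 10 benzyl 2,4-dihydroxy-6-methylbenzoate
Conditions: BnBr, KHCO3, DMF, 25–40 °C
Reagents that add atoms: benzyl bromide, BrCc1ccccc1
Why: SN2 alkylation of the carboxylate; hydrogencarbonate does not deprotonate the phenols, so only the ester forms, and the mild temperature avoids decarboxylation.

Step 6
Reactants: 10 benzyl 2,4-dihydroxy-6-methylbenzoate
Product: 11 benzyl 2-hydroxy-4-methoxy-6-methylbenzoate
Conditions: MeI (1.1 equiv), K2CO3, acetone, reflux
Reagents that add atoms: iodomethane, CI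
Why: Williamson methylation; the 2-hydroxyl is hydrogen-bonded to the ester carbonyl and much less nucleophilic, so the 4-hydroxyl is methylated selectively.

Step 7
Reactants: 11 benzyl 2-hydroxy-4-methoxy-6-methylbenzoate
Product: 12 benzyl 3-formyl-2-hydroxy-4-methoxy-6-methylbenzoate
Conditions: MgCl2, Et3N, (CH2O)n, MeCN, reflux; 1 M HCl work-up
Reagents that add atoms: formaldehyde (as paraformaldehyde), C=O
Why: Magnesium-mediated ortho-formylation (Casnati–Skattebøl): the magnesium phenoxide delivers formaldehyde to C3, the only free ortho carbon and one also activated by the 4-methoxy group, and a second formaldehyde takes up hydride to give the aldehyde.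

Step 8
Reactants: 12 benzyl 3-formyl-2-hydroxy-4-methoxy-6-methylbenzoate
Product: 13 benzyl 2-fluoro-3-formyl-4-methoxy-6-methylbenzoate
Conditions: PhenoFluor, CsF, toluene, 110 °C
Reagents that add atoms: PhenoFluor (1,3-bis(2,6-diisopropylphenyl)-2,2-difluoro-2,3-dihydro-1H-imidazole), CC(C)c1cccc(C(C)C)c1N1C=CN(c2c(C(C)C)cccc2C(C)C)C1(F)F
Why: Deoxyfluorination of a phenol: condensation with the difluoroimidazoline and concerted ipso displacement by fluoride, which is favoured here because the ring carbon lies between a formyl and an ester group.

Step 9
Reactants: 8 tert-butyl 4-(benzyloxy)-6-[(tert-butyldimethylsilyl)oxy]-2-(diethoxymethyl)-3-hydroxy-5-methylbenzoate; 13 benzyl 2-fluoro-3-formyl-4-methoxy-6-methylbenzoate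
Product: 14 benzyl 2-[2-(benzyloxy)-5-(tert-butoxycarbonyl)-4-[(tert-butyldimethylsilyl)oxy]-6-(diethoxymethyl)-3-methylphenoxy]-3-formyl-4-methoxy-6-methylbenzoate
Conditions: K2CO3, 4 Å MS, DMF, 60 °C
Reagents that add atoms: none
Why: Nucleophilic aromatic substitution by addition–elimination: the formyl and ester groups flanking the fluoride stabilise the Meisenheimer intermediate, and the phenoxide attacks perpendicular to ring A, so four ortho groups are tolerated. K2CO3 gives insoluble KF, which spares the aryl silyl ether, and the benzyl ether on the neighbouring oxygen cannot migrate.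

Step 10
Reactants: 14 the diaryl ether aldehyde
Product: 15 benzyl 2-[2-(benzyloxy)-5-(tert-butoxycarbonyl)-4-[(tert-butyldimethylsilyl)oxy]-6-(diethoxymethyl)-3-methylphenoxy]-3-(hydroxymethyl)-4-methoxy-6-methylbenzoate
Conditions: NaBH4, THF/EtOH, 0 °C
Reagents that add atoms: none
Why: Chemoselective borohydride reduction of the aryl aldehyde; the hindered benzyl and tert-butyl esters, the acetal and the silyl ether are inert at 0 °C.

Step 11
Reactants: 15 the benzylic alcohol
Product: 16 benzyl 2-[2-(benzyloxy)-5-(tert-butoxycarbonyl)-4-[(tert-butyldimethylsilyl)oxy]-6-(diethoxymethyl)-3-methylphenoxy]-3-{[(tert-butyldiphenylsilyl)oxy]methyl}-4-methoxy-6-methylbenzoate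
Conditions: TBDPSCl, imidazole, DMF, 25 °C
Reagents that add atoms: tert-butyl(chloro)diphenylsilane, CC(C)(C)[Si](Cl)(c1ccccc1)c1ccccc1
Why: Silylation of the only hydroxyl; the tert-butyldiphenylsilyl ether survives hydrogenolysis and aqueous trifluoroacetic acid and keeps the electron-rich benzylic oxygen from ionising in step 14.

Step 12
Reactants: 16 the silyl-protected diaryl ether
Product: 17 2-[5-(tert-butoxycarbonyl)-4-[(tert-butyldimethylsilyl)oxy]-6-(diethoxymethyl)-2-hydroxy-3-methylphenoxy]-3-{[(tert-butyldiphenylsilyl)oxy]methyl}-4-methoxy-6-methylbenzoic acid
Conditions: H2 (1 atm), 10% Pd/C, EtOAc, 25 °C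
Reagents that add atoms: none
Why: Hydrogenolysis cleaves the aryl benzyl ether and the benzyl ester in one operation; in neutral ethyl acetate the benzylic silyl ether, the diethyl acetal and the diaryl ether are not reduced.

Step 13
Reactants: 17 the hydroxy acid
Product: 18 protected depsidone (seven-membered lactone between the ring A carboxyl and the ring B hydroxyl ortho to the ether oxygen; ring A: OMe, CH3, CH2OTBDPS; ring B: CH3, OTBS, CO2tBu, CH(OEt)2)
Conditions: 2-chloro-1-methylpyridinium iodide, Et3N, CH2Cl2, reflux, slow addition (final 2 mM)
Reagents that add atoms: none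
Why: Mukaiyama lactonisation: the acid is activated by the chloropyridinium salt and captured by the only hydroxyl in the molecule, the phenol ortho to the ether oxygen, closing the seven-membered ring by acyl substitution under high dilution.

Step 14
Reactants: 18 protected depsidone
Product: 20 racemic lactol (the racemate of 22), via bis-silyl lactol 19 (not isolated)
Conditions: TFA/CH2Cl2/H2O (10:10:1), anisole, 0 → 25 °C; evaporate; then HF·pyridine, pyridine, THF, 0 → 25 °C
Reagents that add atoms: water, O
Why: Acidolysis cleaves the tert-butyl ester by alkyl–oxygen fission and hydrolyses the acetal, and the ortho-formyl acid closes spontaneously to the five-membered lactol, formed as a racemate. Buffered hydrogen fluoride then removes both silyl ethers without base, so the aryl ester of the seven-membered ring is not touched.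

Step 15
Reactants: 20 racemic lactol
Product: 21 (R)-diacetate (acetate of the primary alcohol and acetate of the (R)-lactol; phenol free)
Conditions: Ac2O (2.3 equiv), one enantiomer of the isothiourea HyperBTM (10 mol%), iPr2NEt, CHCl3, −20 °C
Reagents that add atoms: acetic anhydride, CC(=O)OC(C)=O
Why: Acylative dynamic kinetic resolution of a 3-hydroxyphthalide: the amine base racemises the lactol through its ring-opened formyl carboxylate faster than the chiral acyl-isothiouronium acylates one enantiomer, so the catalyst sets the configuration of the acylal. The primary alcohol is acetylated without stereochemical consequence, and the chelated, doubly flanked phenol is expected to stay free.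

Step 16
Reactants: 21 (R)-diacetate
Product: 22 the target, (R)-lactol
Conditions: immobilised Burkholderia cepacia lipase, n-BuOH (6 equiv), MTBE, 25 °C; filter, evaporate below 25 °C
Reagents that add atoms: none
Why: Lipase-catalysed alcoholysis in a neutral aprotic medium cleaves both acetates at the acyl–oxygen bond, so the C–O bonds of the stereocentre are not touched and (R) is retained; no base, acid or water is present to open the lactol.

## Compound list

1 | 4-hydroxy-3-methylfuran-2(5H)-one (alpha-methyltetronic acid) | CC1=C(O)COC1=O | starting material
2 | 4-(benzyloxy)-3-methylfuran-2(5H)-one | CC1=C(OCc2ccccc2)COC1=O | intermediate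
3 | 4-(benzyloxy)-2-[(tert-butyldimethylsilyl)oxy]-3-methylfuran | CC1=C(O[Si](C)(C)C(C)(C)C)OC=C1OCc1ccccc1 | intermediate
4 | 3,3-diethoxyprop-1-yne | CCOC(OCC)C#C | starting material
5 | (3,3-diethoxyprop-1-yn-1-yl)lithium (not isolated) | [Li]C#CC(OCC)OCC | intermediate
6 | tert-butyl 4,4-diethoxybut-2-ynoate | CCOC(OCC)C#CC(=O)OC(C)(C)C | intermediate
7 | racemic 7-oxanorbornadiene adduct: tert-butyl 5-(benzyloxy)-1-[(tert-butyldimethylsilyl)oxy]-3-(diethoxymethyl)-6-methyl-7-oxabicyclo[2.2.1]hepta-2,5-diene-2-carboxylate (not isolated) | CC1=C(OCc2ccccc2)C3OC1(O[Si](C)(C)C(C)(C)C)C(C(=O)OC(C)(C)C)=C3C(OCC)OCC | intermediate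
8 | tert-butyl 4-(benzyloxy)-6-[(tert-butyldimethylsilyl)oxy]-2-(diethoxymethyl)-3-hydroxy-5-methylbenzoate | CCOC(OCC)c1c(O)c(OCc2ccccc2)c(C)c(O[Si](C)(C)C(C)(C)C)c1C(=O)OC(C)(C)C | intermediate
9 | 2,4-dihydroxy-6-methylbenzoic acid (orsellinic acid) | Cc1cc(O)cc(O)c1C(=O)O | starting material
10 | benzyl 2,4-dihydroxy-6-methylbenzoate | Cc1cc(O)cc(O)c1C(=O)OCc1ccccc1 | intermediate
11 | benzyl 2-hydroxy-4-methoxy-6-methylbenzoate | COc1cc(C)c(C(=O)OCc2ccccc2)c(O)c1 | intermediate
12 | benzyl 3-formyl-2-hydroxy-4-methoxy-6-methylbenzoate | COc1cc(C)c(C(=O)OCc2ccccc2)c(O)c1C=O | intermediate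
13 | benzyl 2-fluoro-3-formyl-4-methoxy-6-methylbenzoate | COc1cc(C)c(C(=O)OCc2ccccc2)c(F)c1C=O | intermediate
14 | benzyl 2-[2-(benzyloxy)-5-(tert-butoxycarbonyl)-4-[(tert-butyldimethylsilyl)oxy]-6-(diethoxymethyl)-3-methylphenoxy]-3-formyl-4-methoxy-6-methylbenzoate | COc1cc(C)c(C(=O)OCc2ccccc2)c(Oc2c(OCc3ccccc3)c(C)c(O[Si](C)(C)C(C)(C)C)c(C(=O)OC(C)(C)C)c2C(OCC)OCC)c1C=O | intermediate
15 | benzyl 2-[2-(benzyloxy)-5-(tert-butoxycarbonyl)-4-[(tert-butyldimethylsilyl)oxy]-6-(diethoxymethyl)-3-methylphenoxy]-3-(hydroxymethyl)-4-methoxy-6-methylbenzoate | COc1cc(C)c(C(=O)OCc2ccccc2)c(Oc2c(OCc3ccccc3)c(C)c(O[Si](C)(C)C(C)(C)C)c(C(=O)OC(C)(C)C)c2C(OCC)OCC)c1CO | intermediate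
16 | benzyl 2-[2-(benzyloxy)-5-(tert-butoxycarbonyl)-4-[(tert-butyldimethylsilyl)oxy]-6-(diethoxymethyl)-3-methylphenoxy]-3-{[(tert-butyldiphenylsilyl)oxy]methyl}-4-methoxy-6-methylbenzoate | COc1cc(C)c(C(=O)OCc2ccccc2)c(Oc2c(OCc3ccccc3)c(C)c(O[Si](C)(C)C(C)(C)C)c(C(=O)OC(C)(C)C)c2C(OCC)OCC)c1CO[Si](c1ccccc1)(c1ccccc1)C(C)(C)C | intermediate
17 | 2-[5-(tert-butoxycarbonyl)-4-[(tert-butyldimethylsilyl)oxy]-6-(diethoxymethyl)-2-hydroxy-3-methylphenoxy]-3-{[(tert-butyldiphenylsilyl)oxy]methyl}-4-methoxy-6-methylbenzoic acid | COc1cc(C)c(C(=O)O)c(Oc2c(O)c(C)c(O[Si](C)(C)C(C)(C)C)c(C(=O)OC(C)(C)C)c2C(OCC)OCC)c1CO[Si](c1ccccc1)(c1ccccc1)C(C)(C)C | intermediate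
18 | protected depsidone (ring A: OMe, CH3, CH2OTBDPS; ring B: CH3, OTBS, CO2tBu, CH(OEt)2) | COc1cc(C)c2c(c1CO[Si](c1ccccc1)(c1ccccc1)C(C)(C)C)Oc1c(c(C)c(O[Si](C)(C)C(C)(C)C)c(C(=O)OC(C)(C)C)c1C(OCC)OCC)OC2=O | intermediate
19 | racemic bis-silyl lactol (hydroxyphthalide formed; OTBS and CH2OTBDPS still in place; not isolated) | COc1cc(C)c2c(c1CO[Si](c1ccccc1)(c1ccccc1)C(C)(C)C)Oc1c(c(C)c(O[Si](C)(C)C(C)(C)C)c3c1C(O)OC3=O)OC2=O | intermediate
20 | racemic lactol (racemate of the target) | COc1cc(C)c2c(c1CO)Oc1c(c(C)c(O)c3c1C(O)OC3=O)OC2=O | intermediate
21 | (R)-diacetate: primary acetate and (R)-acylal acetate of the target | COc1cc(C)c2c(c1COC(C)=O)Oc1c(c(C)c(O)c3c1[C@H](OC(C)=O)OC3=O)OC2=O | intermediate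
22 | target, (R)-lactol depsidone CNP0367167.1 | COc1cc(C)c2c(c1CO)Oc1c(c(C)c(O)c3c1[C@H](O)OC3=O)OC2=O | target

## Step count and risk

Total step count: 16. Longest linear sequence: 12 steps (steps 5 to 16, from orsellinic acid 9); the ring B branch from 1 is 11 steps.

**Step 4 (key step).**
- What may go wrong: conjugate addition that stops before ring closure; slow cycloaddition of the singly activated alkyne while the silyloxyfuran decomposes; transfer of the silyl group from unreacted 3 to the product phenol.
- Fallback, from 2 back to 8: a stepwise anionic Michael–Dieckmann annulation of the Hauser type. Butenolide 2 is deprotonated at C5 (LiHMDS, THF, −78 °C) and treated with 6. Conjugate addition, attack of the allenolate on the lactone carbonyl and opening of the bridged alkoxide give tert-butyl 4-(benzyloxy)-2-(diethoxymethyl)-3,6-dihydroxy-5-methylbenzoate F1. The non-chelated 3-hydroxyl is acetylated (Ac2O, pyridine, 0 °C) to tert-butyl 3-acetoxy-4-(benzyloxy)-2-(diethoxymethyl)-6-hydroxy-5-methylbenzoate F2. The chelated 6-hydroxyl is silylated (TBSOTf, 2,6-lutidine) to tert-butyl 3-acetoxy-4-(benzyloxy)-6-[(tert-butyldimethylsilyl)oxy]-2-(diethoxymethyl)-5-methylbenzoate F3. Aminolysis of the aryl acetate with pyrrolidine returns 8.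

**Step 8 (deoxyfluorination).**
- What may go wrong: slow condensation of the doubly hydrogen-bonded, doubly flanked phenol with the bulky reagent, and competing attack of the reagent on the aldehyde.
- Fallback, from 12 back to 13: the phenol is converted with sulfuryl fluoride and Et3N into benzyl 2-[(fluorosulfonyl)oxy]-3-formyl-4-methoxy-6-methylbenzoate F4. Anhydrous tetramethylammonium fluoride in DMF then displaces fluorosulfate at the ring carbon to give 13.

**Step 9 (etherification).**
- What may go wrong: steric retardation at a carbon with two ortho groups meeting a phenoxide with two ortho groups; loss of the aryl silyl ether to liberated fluoride, followed by a second arylation.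
- Fallback, from 12 back to 16, with no fluoride: 12 is triflated (Tf2O, pyridine) to benzyl 3-formyl-4-methoxy-6-methyl-2-{[(trifluoromethyl)sulfonyl]oxy}benzoate F5. This is reduced (NaBH4) to benzyl 3-(hydroxymethyl)-4-methoxy-6-methyl-2-{[(trifluoromethyl)sulfonyl]oxy}benzoate F6 and silylated (TBDPSCl, imidazole) to benzyl 3-{[(tert-butyldiphenylsilyl)oxy]methyl}-4-methoxy-6-methyl-2-{[(trifluoromethyl)sulfonyl]oxy}benzoate F7. Reducing the aldehyde first makes the triflate less prone to sulfonyl transfer. Palladium-catalysed C–O coupling of F7 with 8 (Pd(OAc)2, 2-di-tert-butylphosphino-2',4',6'-triisopropylbiphenyl, K3PO4, toluene, 100 °C) gives 16 directly.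

**Step 14 (unmasking).**
- What may go wrong: ionisation of the benzylic C–O bond in strong acid followed by Friedel–Crafts alkylation of ring A; capture of the lactol by the ethanol set free; incomplete removal of the hindered aryl silyl ether.
- Fallback, from 18 back to 20, with no new compounds: the protic acid is replaced by silyl-transfer cleavage. TMSOTf and 2,6-lutidine in CH2Cl2 at 0 °C convert the tert-butyl ester into a silyl ester and the acetal into a pyridinium adduct; water then gives 19, which is isolated. Buffered HF·pyridine completes the sequence to 20. The benzylic ether never meets a free Brønsted acid.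

**Step 15 (dynamic kinetic acylation).**
- What may go wrong: poor discrimination between the lactol enantiomers, because the lactol is flanked by the ring B ether carbon and three hydroxyls compete for the acyl donor; racemisation that is too slow relative to acylation.
- Fallback, from 20 back to 21: resolution with recycling. 20 is acetylated without a chiral catalyst (Ac2O, pyridine) to the racemic diacetate F8. Chromatography on a chiral stationary phase gives 21 and the (S)-diacetate F9. F9 is deacylated with lipase and n-BuOH to 20, which racemises under the basic acetylation conditions and re-enters the cycle.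

**Step 16 (enzymatic deacylation).**
- What may go wrong: racemisation of the freed lactol through ring opening during reaction or isolation, and slow turnover of the hindered acylal by the enzyme.
- Fallback, from 20 back to 22: step 15 is run with pent-4-enoic anhydride in place of acetic anhydride to give the (R)-bis(pent-4-enoate) F10. Iodine in aqueous THF, buffered with NaHCO3 solid, removes both pentenoyl groups by iodolactonisation under neutral, non-enzymatic conditions and releases 22.

## Further compounds

F1 | step 4 | tert-butyl 4-(benzyloxy)-2-(diethoxymethyl)-3,6-dihydroxy-5-methylbenzoate | CCOC(OCC)c1c(O)c(OCc2ccccc2)c(C)c(O)c1C(=O)OC(C)(C)C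
F2 | step 4 | tert-butyl 3-acetoxy-4-(benzyloxy)-2-(diethoxymethyl)-6-hydroxy-5-methylbenzoate | CCOC(OCC)c1c(OC(C)=O)c(OCc2ccccc2)c(C)c(O)c1C(=O)OC(C)(C)C
F3 | step 4 | tert-butyl 3-acetoxy-4-(benzyloxy)-6-[(tert-butyldimethylsilyl)oxy]-2-(diethoxymethyl)-5-methylbenzoate | CCOC(OCC)c1c(OC(C)=O)c(OCc2ccccc2)c(C)c(O[Si](C)(C)C(C)(C)C)c1C(=O)OC(C)(C)C
F4 | step 8 | benzyl 2-[(fluorosulfonyl)oxy]-3-formyl-4-methoxy-6-methylbenzoate | COc1cc(C)c(C(=O)OCc2ccccc2)c(OS(=O)(=O)F)c1C=O
F5 | step 9 | benzyl 3-formyl-4-methoxy-6-methyl-2-{[(trifluoromethyl)sulfonyl]oxy}benzoate | COc1cc(C)c(C(=O)OCc2ccccc2)c(OS(=O)(=O)C(F)(F)F)c1C=O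
F6 | step 9 | benzyl 3-(hydroxymethyl)-4-methoxy-6-methyl-2-{[(trifluoromethyl)sulfonyl]oxy}benzoate | COc1cc(C)c(C(=O)OCc2ccccc2)c(OS(=O)(=O)C(F)(F)F)c1CO
F7 | step 9 | benzyl 3-{[(tert-butyldiphenylsilyl)oxy]methyl}-4-methoxy-6-methyl-2-{[(trifluoromethyl)sulfonyl]oxy}benzoate | COc1cc(C)c(C(=O)OCc2ccccc2)c(OS(=O)(=O)C(F)(F)F)c1CO[Si](c1ccccc1)(c1ccccc1)C(C)(C)C
F0 | step 14 | none | none
F8 | step 15 | racemic diacetate (racemate of 21) | COc1cc(C)c2c(c1COC(C)=O)Oc1c(c(C)c(O)c3c1C(OC(C)=O)OC3=O)OC2=O
F9 | step 15 | (S)-diacetate (enantiomer of 21) | COc1cc(C)c2c(c1COC(C)=O)Oc1c(c(C)c(O)c3c1[C@@H](OC(C)=O)OC3=O)OC2=O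
F10 | step 16 | (R)-bis(pent-4-enoate): pent-4-enoate of the primary alcohol and of the (R)-lactol | COc1cc(C)c2c(c1COC(=O)CCC=C)Oc1c(c(C)c(O)c3c1[C@H](OC(=O)CCC=C)OC3=O)OC2=O
A1 | alternative 1 | 2-[6-(dimethoxymethyl)-5-(methoxycarbonyl)-2,4-bis(methoxymethoxy)-3-methylphenoxy]-6-methoxy-4-methylbenzoic acid | COc1cc(C)cc(Oc2c(OCOC)c(C)c(OCOC)c(C(=O)OC)c2C(OC)OC)c1C(=O)O
A2 | alternative 1 | 3-methoxy-5-methylbenzyne | COC1=CC(C)=CC#C1
A3 | alternative 2 | 2-bromo-3-(dimethoxymethyl)-4-(methoxycarbonyl)-5-(methoxymethoxy)-6-methylphenyl 2,4-dihydroxy-6-methylbenzoate | Cc1cc(O)cc(O)c1C(=O)Oc1c(Br)c(C(OC)OC)c(C(=O)OC)c(OCOC)c1C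
A4 | alternative 2 | 2-bromo-3-(dimethoxymethyl)-4-(methoxycarbonyl)-5-(methoxymethoxy)-6-methylphenyl 3,5,7-trioxooctanoate | CC(=O)CC(=O)CC(=O)CC(=O)Oc1c(Br)c(C(OC)OC)c(C(=O)OC)c(OCOC)c1C
A5 | alternative 3 | protected depsidone (ring A: OMe, CH3, CH2OTBS; ring B: CH3, OMOM, CO2Me, CH(OMe)2) | COc1cc(C)c2c(c1CO[Si](C)(C)C(C)(C)C)Oc1c(c(C)c(OCOC)c(C(=O)OC)c1C(OC)OC)OC2=O
A6 | alternative 3 | 2-pyranone fused to the seven-membered dioxepinone (6-methyl, 3-silyloxymethyl) | CC1=C2C(=O)Oc3c(C)c(OCOC)c(C(=O)OC)c(C(OC)OC)c3OC2=C(CO[Si](C)(C)C(C)(C)C)C(=O)O1
A7 | alternative 3 | 1,1-dimethoxyethene | COC(=C)OC
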